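**Retrosynthetic overview**
1. Target ⇒ cut the acyl C–CH2 bond (new linear-selective hydroacylation, last step, no protecting groups): 5,7-dihydroxy-2,2-dimethylchroman-6-carbaldehyde + 2-prenyl-4-vinylphenol.
2. Chroman aldehyde ⇒ C6–CHO bond by directed ortho-metalation between two OMOM groups ⇒ 2,2-dimethylchroman-5,7-diol.
3. Chroman diol ⇒ aryl C–C and O–C bonds of the pyran ⇒ phloroglucinol + 2-methylbut-3-en-2-ol.
4. Vinylphenol ⇒ Wittig methylenation of 4-hydroxy-3-prenylbenzaldehyde ⇒ ortho C-prenylation of 4-hydroxybenzaldehyde with prenyl bromide.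
5. Ring order: both benzene rings are bought. The dihydropyran is the only ring made and is made first, so acid never meets the B-ring o-prenylphenol.

Assumption: the SMILES has no stereocentre and no E/Z-stereogenic double bond, so the target is achiral and "single enantiomer" needs no stereocontrol.

**Step 1**
Reactants: 1 phloroglucinol; 2 2-methylbut-3-en-2-ol
Product: 4 2,2-dimethylchroman-5,7-diol, via 2-prenylphloroglucinol 3 (not isolated)
Conditions: Amberlyst-15 (H+ resin, cat.), THF, 65 °C, 1 in 3-fold excess
Reagents that add atoms: none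
Why: The acid ionises 2 to the prenyl cation, which C-alkylates the electron-rich ring (Friedel–Crafts prenylation), and the same acid closes the ring by intramolecular hydroalkoxylation; the two ortho OH groups of 3 are equivalent, so only one chroman can form, excess 1 suppresses double annulation, and no stereocentre arises.

**Step 2**
Reactants: 4 2,2-dimethylchroman-5,7-diol
Product: 5 5,7-bis(methoxymethoxy)-2,2-dimethylchroman
Conditions: MOMCl (2.6 equiv), i-Pr2NEt (3.5 equiv), CH2Cl2, 0 °C → rt
Reagents that add atoms: chloromethyl methyl ether (MOMCl), COCCl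
Why: Williamson-type O-alkylation of both free phenols with the hard electrophile MOMCl installs two strong ortho-directing groups, and the chroman ether is inert to amine base.

**Step 3**
Reactants: 5 5,7-bis(methoxymethoxy)-2,2-dimethylchroman
Product: 8 5,7-bis(methoxymethoxy)-2,2-dimethylchroman-6-carbaldehyde, via C6-aryllithium 6 (not isolated), via lithium hemiaminal alkoxide 7 (not isolated)
Conditions: n-BuLi (1.2 equiv), TMEDA (1.2 equiv), THF, 0 °C, 1 h; DMF (3 equiv), 0 °C → rt; H2O
Reagents that add atoms: N,N-dimethylformamide (DMF), CN(C)C=O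
Why: Directed ortho-metalation followed by DMF formylation: C6–H lies between two chelating OMOM groups (cooperative 1,3-direction), whereas C8–H has only one OMOM and the poorly coordinating hindered tertiary ring ether, so lithiation and formylation occur at C6.

**Step 4**
Reactants: 8 5,7-bis(methoxymethoxy)-2,2-dimethylchroman-6-carbaldehyde
Product: 9 5,7-dihydroxy-2,2-dimethylchroman-6-carbaldehyde
Conditions: conc. HCl (cat.), MeOH, 45 °C
Reagents that add atoms: none
Why: Acid-catalysed acetal exchange (MOM cleavage) with methanol frees both phenols, which then hydrogen-bond to the aldehyde, while the chroman ether and the deactivated aldehyde tolerate dilute acid at this temperature.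

**Step 5**
Reactants: 10 4-hydroxybenzaldehyde; 11 prenyl bromide (1-bromo-3-methylbut-2-ene)
Product: 12 4-hydroxy-3-(3-methylbut-2-enyl)benzaldehyde
Conditions: KOH, H2O, rt, 24 h
Reagents that add atoms: none
Why: Ambident phenoxide alkylation: water solvates the phenoxide oxygen strongly, so SN2 attack on the soft allylic bromide goes largely through the ortho carbon (para is blocked) and rearomatisation follows; the O-prenyl ether is a separable by-product.

**Step 6**
Reactants: 12 4-hydroxy-3-(3-methylbut-2-enyl)benzaldehyde
Product: 13 2-(3-methylbut-2-enyl)-4-vinylphenol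
Conditions: Ph3PCH3Br (2.5 equiv), KOt-Bu (2.5 equiv), THF, 0 °C → rt; aq NH4Cl; used at once, stored with BHT
Reagents that add atoms: methyltriphenylphosphonium bromide, C[P+](c1ccccc1)(c1ccccc1)c1ccccc1.[Br-]
Why: Wittig methylenation with the non-stabilised ylide in excess, which first deprotonates the phenol and then still olefinates the phenoxide aldehyde, while the trisubstituted prenyl alkene is untouched.

**Step 7**
Reactants: 9 5,7-dihydroxy-2,2-dimethylchroman-6-carbaldehyde; 13 2-(3-methylbut-2-enyl)-4-vinylphenol
Product: 14 1-(5,7-dihydroxy-2,2-dimethylchroman-6-yl)-3-[4-hydroxy-3-(3-methylbut-2-enyl)phenyl]propan-1-one (target)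
Conditions: [Rh(cod)OMe]2 (2.5 mol%), bulky BINOL-derived N,N-bis(1-phenylethyl)phosphoramidite (10 mol%, ligand chirality irrelevant), K3PO4 (10 mol%), BHT (2 mol%), 2-MeTHF, 70 °C, Ar, 13 (1.5 equiv)
Reagents that add atoms: none
Why: Proposed new method: linear-selective, chelation-assisted Rh(I) hydroacylation of an unprotected 4-vinylphenol by a 2,6-dihydroxybenzaldehyde; catalytic base deprotonates only the more acidic aldehyde-conjugated OH of 9 (pKa about 7–8 against about 10 for 13), the Rh(I) phenoxide adds oxidatively into the adjacent formyl C–H bond to give a five-membered O,C-chelated acyl-Rh(III) hydride that resists decarbonylation, the monosubstituted vinyl group of 13 binds and inserts while the trisubstituted prenyl alkene is too hindered to coordinate, hydride insertion is reversible so the branched benzylic Rh-alkyl reverts because C–C reductive elimination of a secondary alkyl onto the doubly ortho-substituted aroyl group inside the pocket of the bulky π-acidic ligand is much slower than that of the primary 2-arylethyl group (Curtin–Hammett control), and elimination gives 14 with every atom of both partners and no stereocentre; the closest known reaction type is the Rh/phosphoramidite-catalysed linear hydroacylation of unactivated terminal alkenes with salicylaldehydes, which to my knowledge has not been shown for vinylarenes (normally branched-selective), free vinylphenols or 2,6-dihydroxybenzaldehydes.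

**Compound list**
1 | phloroglucinol | Oc1cc(O)cc(O)c1 | starting material
2 | 2-methylbut-3-en-2-ol | CC(C)(O)C=C | starting material
3 | 2-prenylphloroglucinol, 2-(3-methylbut-2-enyl)benzene-1,3,5-triol (not isolated) | CC(C)=CCc1c(O)cc(O)cc1O | intermediate
4 | 2,2-dimethylchroman-5,7-diol | CC1(C)CCc2c(O)cc(O)cc2O1 | intermediate
5 | 5,7-bis(methoxymethoxy)-2,2-dimethylchroman | CC1(C)CCc2c(OCOC)cc(OCOC)cc2O1 | intermediate
6 | C6-aryllithium, 6-lithio-5,7-bis(methoxymethoxy)-2,2-dimethylchroman (not isolated) | CC1(C)CCc2c(OCOC)c([Li])c(OCOC)cc2O1 | intermediate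
7 | lithium hemiaminal alkoxide from 6 and DMF (not isolated, racemic transient centre) | CC1(C)CCc2c(OCOC)c(C([O-])N(C)C)c(OCOC)cc2O1.[Li+] | intermediate
8 | 5,7-bis(methoxymethoxy)-2,2-dimethylchroman-6-carbaldehyde | CC1(C)CCc2c(OCOC)c(C=O)c(OCOC)cc2O1 | intermediate
9 | 5,7-dihydroxy-2,2-dimethylchroman-6-carbaldehyde | CC1(C)CCc2c(O)c(C=O)c(O)cc2O1 | intermediate
10 | 4-hydroxybenzaldehyde | O=Cc1ccc(O)cc1 | starting material
11 | prenyl bromide (1-bromo-3-methylbut-2-ene) | CC(C)=CCBr | starting material
12 | 4-hydroxy-3-(3-methylbut-2-enyl)benzaldehyde | CC(C)=CCc1cc(C=O)ccc1O | intermediate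
13 | 2-(3-methylbut-2-enyl)-4-vinylphenol | CC(C)=CCc1cc(C=C)ccc1O | intermediate
14 | 1-(5,7-dihydroxy-2,2-dimethylchroman-6-yl)-3-[4-hydroxy-3-(3-methylbut-2-enyl)phenyl]propan-1-one (achiral) | CC(C)=CCc1cc(CCC(=O)c2c(O)cc3c(c2O)CCC(C)(C)O3)ccc1O | target

**Step count**
Total steps: 7. Longest linear sequence: 5 (steps 1, 2, 3, 4, 7). The second branch is steps 5, 6, 7.

**Three steps most likely to fail**

Step 7 (proposed new hydroacylation).
- Risks: the branched α-aryl ketone may form through an η3-benzyl rhodium species, 13 may polymerise, and the chelating product may inhibit the catalyst.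
- The fallback uses known chemistry. It sets out from 5 and 12 and comes back to the route at 14.
- Compound 5 is lithiated as in step 3 (through 6) and quenched with N-methoxy-N-methylacetamide to give 1-[5,7-bis(methoxymethoxy)-2,2-dimethylchroman-6-yl]ethanone F1.
- Compound 12 is protected with MOMCl and i-Pr2NEt in CH2Cl2 as 4-(methoxymethoxy)-3-(3-methylbut-2-enyl)benzaldehyde F2.
- Claisen–Schmidt condensation of the two (KOH, EtOH, rt) gives (E)-1-[5,7-bis(methoxymethoxy)-2,2-dimethylchroman-6-yl]-3-[4-(methoxymethoxy)-3-(3-methylbut-2-enyl)phenyl]prop-2-en-1-one F3.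
- Catalytic copper hydride conjugate reduction (Cu(OAc)2·H2O, 1,2-bis(diphenylphosphino)benzene, PMHS, t-BuOH, toluene, rt) reduces only the enone C=C and leaves the prenyl group. It gives 1-[5,7-bis(methoxymethoxy)-2,2-dimethylchroman-6-yl]-3-[4-(methoxymethoxy)-3-(3-methylbut-2-enyl)phenyl]propan-1-one F4.
- Brief treatment with dilute HCl in MeOH at rt removes the three MOM groups without cyclising the o-prenylphenol and gives 14.

Step 3 (C6 versus C8 lithiation).
- Risk: some C8 metalation would give the isomeric 8-carbaldehyde.
- The fallback fixes the regiochemistry by symmetry instead of by competing directing groups. It sets out from 1 and comes back at 9.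
- Vilsmeier–Haack formylation of 1 (POCl3, DMF, then H2O) gives 2,4,6-trihydroxybenzaldehyde F5.
- Its only non-chelated and most acidic OH (para to CHO) is alkylated with 3-chloro-3-methylbut-1-yne (CuCl2 cat., DBU, MeCN, 0 °C) to give 2,6-dihydroxy-4-(2-methylbut-3-yn-2-yloxy)benzaldehyde F6.
- Heating in xylene at 140 °C triggers the aryl propargyl Claisen rearrangement, 1,5-H shift and oxa-6π closure. Both ortho positions are equivalent, so the only possible product is 5,7-dihydroxy-2,2-dimethyl-2H-chromene-6-carbaldehyde F7.
- Hydrogenation of the chromene C3=C4 bond (H2 1 atm, Pd/C, EtOAc, rt, one equivalent taken up) gives 9.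

Step 5 (C- versus O-prenylation).
- Risk: the yield is modest because of the O-prenyl ether and double alkylation.
- The fallback replaces direct C-alkylation by O-alkylation and a [3,3] shift. It sets out from 10 and comes back at 12.
- Compound 10 is etherified with 3-chloro-3-methylbut-1-yne (CuCl2 cat., DBU, MeCN, 0 °C) to give 4-(2-methylbut-3-yn-2-yloxy)benzaldehyde F8.
- Lindlar semihydrogenation (H2, Pd/CaCO3–Pb, quinoline, EtOAc) gives 4-(2-methylbut-3-en-2-yloxy)benzaldehyde F9.
- Aromatic Claisen rearrangement (N,N-diethylaniline, 130–150 °C) delivers the prenyl group, with allyl inversion, to the ortho carbon only and gives 12.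

**Further compounds**
F1 | step 7 | 1-[5,7-bis(methoxymethoxy)-2,2-dimethylchroman-6-yl]ethanone | CC1(C)CCc2c(OCOC)c(C(C)=O)c(OCOC)cc2O1
F2 | step 7 | 4-(methoxymethoxy)-3-(3-methylbut-2-enyl)benzaldehyde | CC(C)=CCc1cc(C=O)ccc1OCOC
F3 | step 7 | (E)-1-[5,7-bis(methoxymethoxy)-2,2-dimethylchroman-6-yl]-3-[4-(methoxymethoxy)-3-(3-methylbut-2-enyl)phenyl]prop-2-en-1-one | CC(C)=CCc1cc(/C=C/C(=O)c2c(OCOC)cc3c(c2OCOC)CCC(C)(C)O3)ccc1OCOC
F4 | step 7 | 1-[5,7-bis(methoxymethoxy)-2,2-dimethylchroman-6-yl]-3-[4-(methoxymethoxy)-3-(3-methylbut-2-enyl)phenyl]propan-1-one | CC(C)=CCc1cc(CCC(=O)c2c(OCOC)cc3c(c2OCOC)CCC(C)(C)O3)ccc1OCOC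
F5 | step 3 | 2,4,6-trihydroxybenzaldehyde | O=Cc1c(O)cc(O)cc1O
F6 | step 3 | 2,6-dihydroxy-4-(2-methylbut-3-yn-2-yloxy)benzaldehyde | C#CC(C)(C)Oc1cc(O)c(C=O)c(O)c1
F7 | step 3 | 5,7-dihydroxy-2,2-dimethyl-2H-chromene-6-carbaldehyde | CC1(C)C=Cc2c(O)c(C=O)c(O)cc2O1
F8 | step 5 | 4-(2-methylbut-3-yn-2-yloxy)benzaldehyde | C#CC(C)(C)Oc1ccc(C=O)cc1
F9 | step 5 | 4-(2-methylbut-3-en-2-yloxy)benzaldehyde | C=CC(C)(C)Oc1ccc(C=O)cc1
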